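**Retrosynthetic overview**
- Sophoranone is taken back to its 7,4'-bis-O-TBS ether, which is cleaved last with buffered fluoride.
- The strategy rests on ring C (O1, C2, C3, C4, C4a, C8a). Its carbonyl carbon C4 sits on C4a next to the O1-bearing C8a, so C3–C4 and C2–H can come from the formyl C–H bond of a salicylaldehyde added across an O1–C2(=C3H2) 1-arylvinyl ether.
- The aldehyde is unmasked only after the enol ether exists: CHO from an aryl bromide (Br–Li exchange, DMF), and the enol ether from an aryl ester by carbonyl methylenation.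
- The ester comes from a ring A bromophenol (resorcinol, two directed lithiations, hydroxyl differentiation) and a ring B benzoic acid (4-bromophenol, two successive ortho-prenylations, carboxylation).
- Rings A and B are aromatic from the start; ring C is the only ring formed, in the key step.

Key step: step 13

Remark: half-reacted species of the twofold like operations (steps 1, 4 and 14) and phenoxide or carboxylate salts formed in passing are not numbered; organolithium intermediates and the formylation adduct are. Prenyl = 3-methylbut-2-enyl, MOM = methoxymethyl, TBS = tert-butyldimethylsilyl.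

**Ring A fragment**

Step 1
Reactants: 1 resorcinol
Product: 2 1,3-bis(methoxymethoxy)benzene
Conditions: MOMCl (2.5 equiv), i-Pr2NEt, CH2Cl2, 0 °C → rt
Reagents that add atoms: chloromethyl methyl ether (MOMCl), COCCl
Why: Twofold O-alkylation of the phenols by the α-chloro ether (Williamson-type etherification) should give the bis-acetal, which is the directing group for both lithiations.

Step 2
Reactants: 2 1,3-bis(methoxymethoxy)benzene; 3 prenyl bromide
Product: 5 1,3-bis(methoxymethoxy)-2-prenylbenzene, via aryllithium 4 (not isolated)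
Conditions: n-BuLi, THF, 0 °C; then CuBr·SMe2 (10 mol %), prenyl bromide, −78 °C → rt
Reagents that add atoms: none
Why: Directed ortho-metalation takes place at C2 between the two MOM ethers, and copper-catalysed SN2 allylation of the aryllithium should give the linear prenyl arene.

Step 3
Reactants: 5 1,3-bis(methoxymethoxy)-2-prenylbenzene
Product: 7 1-bromo-2,4-bis(methoxymethoxy)-3-prenylbenzene, via aryllithium 6 (not isolated)
Conditions: n-BuLi, TMEDA, THF, −20 → 0 °C; then BrCl2C–CCl2Br, −78 °C → rt
Reagents that add atoms: 1,2-dibromo-1,1,2,2-tetrachloroethane, BrC(Cl)(Cl)C(Cl)(Cl)Br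
Why: A second directed ortho-metalation at the ring C–H next to a MOM ether (kinetically preferred over the benzylic/allylic CH2) is followed by bromine transfer from the polyhaloethane, which marks the future C4a with a latent formyl group without an electrophile that could touch the prenyl alkene.

Step 4
Reactants: 7 1-bromo-2,4-bis(methoxymethoxy)-3-prenylbenzene
Product: 8 4-bromo-2-prenylbenzene-1,3-diol
Conditions: 3 M aq. HCl, MeOH, 40 °C
Reagents that add atoms: none
Why: Acid-catalysed acetal methanolysis should remove both MOM groups under dilute conditions that are commonly used on ortho-prenyl phenols without cyclisation to the chroman.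

Step 5
Reactants: 8 4-bromo-2-prenylbenzene-1,3-diol
Product: 9 6-bromo-3-(tert-butyldimethylsilyloxy)-2-prenylphenol
Conditions: TBSCl (1.0 equiv), imidazole, CH2Cl2, −20 → 0 °C
Reagents that add atoms: tert-butyldimethylsilyl chloride (TBSCl), CC(C)(C)[Si](C)(C)Cl
Why: Site-selective O-silylation should occur at the hydroxyl with one free ortho position, because the other hydroxyl is flanked by Br and prenyl and hydrogen-bonded to bromine.

**Ring B fragment**

Step 6
Reactants: 10 4-bromophenol; 3 prenyl bromide
Product: 11 4-bromo-2-prenylphenol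
Conditions: NaH (1.1 equiv), toluene, 0 °C → rt; then prenyl bromide (1.05 equiv), rt
Reagents that add atoms: none
Why: A sodium phenoxide reacting as a tight ion pair in a non-polar solvent is alkylated at the ortho carbon rather than at oxygen, and with the para position blocked by bromine one prenyl group should enter ortho; the aryl prenyl ether by-product is removed at this stage.

Step 7
Reactants: 11 4-bromo-2-prenylphenol; 3 prenyl bromide
Product: 12 4-bromo-2,6-diprenylphenol
Conditions: NaH (1.1 equiv), toluene, 0 °C → rt; then prenyl bromide (1.1 equiv), rt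
Reagents that add atoms: none
Why: The same ortho C-alkylation of the sodium phenoxide is repeated on the purified mono-prenyl phenol, whose only free ortho position takes the second prenyl group.

Step 8
Reactants: 12 4-bromo-2,6-diprenylphenol
Product: 13 (4-bromo-2,6-diprenylphenoxy)(tert-butyl)dimethylsilane
Conditions: TBSCl, imidazole, DMAP (cat.), DMF, 50 °C
Reagents that add atoms: tert-butyldimethylsilyl chloride (TBSCl), CC(C)(C)[Si](C)(C)Cl
Why: O-silylation of the doubly ortho-substituted phenol needs gentle warming and gives a hindered aryl silyl ether that should survive organolithium chemistry.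

Step 9
Reactants: 13 (4-bromo-2,6-diprenylphenoxy)(tert-butyl)dimethylsilane
Product: 15 4-(tert-butyldimethylsilyloxy)-3,5-diprenylbenzoic acid, via aryllithium 14 (not isolated)
Conditions: n-BuLi, THF, −78 °C; CO2; then 1 M HCl, 0 °C
Reagents that add atoms: carbon dioxide, O=C=O
Why: Bromine–lithium exchange followed by carboxylation of the aryllithium should give the acid; the lithium is para to the silyl ether, so no silyl migration is possible.

**Fragment union and end game**

Step 10
Reactants: 9 6-bromo-3-(tert-butyldimethylsilyloxy)-2-prenylphenol; 15 4-(tert-butyldimethylsilyloxy)-3,5-diprenylbenzoic acid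
Product: 16 6-bromo-3-(tert-butyldimethylsilyloxy)-2-prenylphenyl 4-(tert-butyldimethylsilyloxy)-3,5-diprenylbenzoate
Conditions: DCC, DMAP (0.2 equiv), CH2Cl2, 0 °C → rt
Reagents that add atoms: none
Why: Steglich esterification through the acylpyridinium ion should acylate the hindered phenol without the free HCl that an acid chloride route would expose the prenyl groups to.

Step 11
Reactants: 16 6-bromo-3-(tert-butyldimethylsilyloxy)-2-prenylphenyl 4-(tert-butyldimethylsilyloxy)-3,5-diprenylbenzoate
Product: 17 tert-butyl{4-bromo-3-[1-(4-(tert-butyldimethylsilyloxy)-3,5-diprenylphenyl)vinyloxy]-2-prenylphenoxy}dimethylsilane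
Conditions: Cp2TiMe2 (3 equiv), toluene, 70 °C, dark; filtration through basic alumina
Reagents that add atoms: dimethyltitanocene (Cp2TiMe2), [CH3-].[CH3-].[Ti+4].c1cc[cH-]c1.c1cc[cH-]c1
Why: Petasis methylenation (Cp2Ti=CH2, [2+2] with the ester carbonyl, cycloreversion) converts aryl benzoates into 1-aryloxy-1-arylethenes under non-acidic conditions that leave the aryl bromide, silyl ethers and trisubstituted alkenes alone.

Step 12
Reactants: 17 tert-butyl{4-bromo-3-[1-(4-(tert-butyldimethylsilyloxy)-3,5-diprenylphenyl)vinyloxy]-2-prenylphenoxy}dimethylsilane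
Product: 20 4-(tert-butyldimethylsilyloxy)-2-{1-[4-(tert-butyldimethylsilyloxy)-3,5-diprenylphenyl]vinyloxy}-3-prenylbenzaldehyde, via aryllithium 18 (not isolated), via lithium hemiaminolate 19 (not isolated)
Conditions: n-BuLi (1.05 equiv), THF, −78 °C, 10 min; DMF, −78 → 0 °C; aq. NH4Cl
Reagents that add atoms: N,N-dimethylformamide (DMF), CN(C)C=O
Why: Bromine–lithium exchange at −78 °C should be much faster than addition of n-BuLi to the aryloxystyrene, and formylation of the aryllithium with DMF releases the aldehyde on a near-neutral quench that the acid-sensitive enol ether tolerates.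

Step 13
Reactants: 20 4-(tert-butyldimethylsilyloxy)-2-{1-[4-(tert-butyldimethylsilyloxy)-3,5-diprenylphenyl]vinyloxy}-3-prenylbenzaldehyde
Product: 21 (2S)-7-(tert-butyldimethylsilyloxy)-2-[4-(tert-butyldimethylsilyloxy)-3,5-diprenylphenyl]-8-prenylchroman-4-one
Conditions: [Rh(cod)Cl]2 (5 mol %), DTBM-SEGPHOS (10 mol %, one antipode), AgBF4 (10 mol %, AgCl filtered off), 4 Å MS, ClCH2CH2Cl, 60 °C
Reagents that add atoms: none
Why: Proposed new method: a cationic bisphosphine complex of monovalent rhodium inserts into the formyl C–H bond of 20 to give an acyl hydride of trivalent rhodium in which the tethered enol ether alkene (O1–C2=C3) fills the vacant site and so holds back decarbonylation; the hydride then migrates to C2, rhodium takes the unsubstituted C3, and C–C reductive elimination from the seven-membered acyl alkyl rhodacycle forms C3–C4. The closest known reaction type is the rhodium bisphosphine-catalysed enantioselective endo hydroacylation of ortho-allylbenzaldehydes carrying 1,1-disubstituted alkenes to 3-substituted tetralones, of which 20 is the analogue with O1 in place of the benzylic CH2. Ring C (O1, C2, C3, C4, C4a, C8a) closes in a net 6-endo-trig mode. The C2 stereocentre is set in the enantiofacial hydride transfer to C2 under control of the C2-symmetric bisphosphine, and the ligand antipode that delivers 2S is fixed in the first screen. Endo over exo selectivity is needed and should follow from the 1,1-disubstitution, since the exo path would place rhodium on the fully substituted C2 and build a quaternary centre in a benzofuranone, while the C8 prenyl group beside O1 turns the vinyl group towards the formyl group. The vinyl ether has no allylic hydrogen to isomerise, the prenyl double bonds are trisubstituted and far from the acyl metal centre, and in the absence of base or Brønsted acid the flavanone cannot equilibrate with its chalcone.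

Step 14
Reactants: 21 (2S)-7-(tert-butyldimethylsilyloxy)-2-[4-(tert-butyldimethylsilyloxy)-3,5-diprenylphenyl]-8-prenylchroman-4-one
Product: 22 sophoranone, (2S)-7-hydroxy-2-(4-hydroxy-3,5-diprenylphenyl)-8-prenylchroman-4-one
Conditions: Bu4NF/AcOH (1:1, 3 equiv), THF, 0 °C → rt
Reagents that add atoms: none
Why: Fluoride-mediated cleavage of both aryl silyl ethers in an acetic acid-buffered medium keeps the phenols protonated, so the phenoxide-driven retro-oxa-Michael opening that would racemise C2 should not start, and the prenyl groups see no strong acid.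

**Compound list**
1 | resorcinol | Oc1cccc(O)c1 | starting material
2 | 1,3-bis(methoxymethoxy)benzene | COCOc1cccc(OCOC)c1 | intermediate
3 | prenyl bromide (1-bromo-3-methylbut-2-ene) | CC(C)=CCBr | starting material
4 | [2,6-bis(methoxymethoxy)phenyl]lithium | [Li]c1c(OCOC)cccc1OCOC | intermediate
5 | 1,3-bis(methoxymethoxy)-2-(3-methylbut-2-enyl)benzene | CC(C)=CCc1c(OCOC)cccc1OCOC | intermediate
6 | [2,4-bis(methoxymethoxy)-3-(3-methylbut-2-enyl)phenyl]lithium | [Li]c1ccc(OCOC)c(CC=C(C)C)c1OCOC | intermediate
7 | 1-bromo-2,4-bis(methoxymethoxy)-3-(3-methylbut-2-enyl)benzene | Brc1ccc(OCOC)c(CC=C(C)C)c1OCOC | intermediate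
8 | 4-bromo-2-(3-methylbut-2-enyl)benzene-1,3-diol | CC(C)=CCc1c(O)ccc(Br)c1O | intermediate
9 | 6-bromo-3-(tert-butyldimethylsilyloxy)-2-(3-methylbut-2-enyl)phenol | CC(C)=CCc1c(O)c(Br)ccc1O[Si](C)(C)C(C)(C)C | intermediate
10 | 4-bromophenol | Oc1ccc(Br)cc1 | starting material
11 | 4-bromo-2-(3-methylbut-2-enyl)phenol | CC(C)=CCc1cc(Br)ccc1O | intermediate
12 | 4-bromo-2,6-bis(3-methylbut-2-enyl)phenol | CC(C)=CCc1cc(Br)cc(CC=C(C)C)c1O | intermediate
13 | [4-bromo-2,6-bis(3-methylbut-2-enyl)phenoxy](tert-butyl)dimethylsilane | CC(C)=CCc1cc(Br)cc(CC=C(C)C)c1O[Si](C)(C)C(C)(C)C | intermediate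
14 | [4-(tert-butyldimethylsilyloxy)-3,5-bis(3-methylbut-2-enyl)phenyl]lithium | CC(C)=CCc1cc([Li])cc(CC=C(C)C)c1O[Si](C)(C)C(C)(C)C | intermediate
15 | 4-(tert-butyldimethylsilyloxy)-3,5-bis(3-methylbut-2-enyl)benzoic acid | CC(C)=CCc1cc(C(=O)O)cc(CC=C(C)C)c1O[Si](C)(C)C(C)(C)C | intermediate
16 | 6-bromo-3-(tert-butyldimethylsilyloxy)-2-(3-methylbut-2-enyl)phenyl 4-(tert-butyldimethylsilyloxy)-3,5-bis(3-methylbut-2-enyl)benzoate | CC(C)=CCc1cc(C(=O)Oc2c(Br)ccc(O[Si](C)(C)C(C)(C)C)c2CC=C(C)C)cc(CC=C(C)C)c1O[Si](C)(C)C(C)(C)C | intermediate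
17 | tert-butyl{4-bromo-3-[1-(4-(tert-butyldimethylsilyloxy)-3,5-bis(3-methylbut-2-enyl)phenyl)vinyloxy]-2-(3-methylbut-2-enyl)phenoxy}dimethylsilane | CC(C)=CCc1cc(C(=C)Oc2c(Br)ccc(O[Si](C)(C)C(C)(C)C)c2CC=C(C)C)cc(CC=C(C)C)c1O[Si](C)(C)C(C)(C)C | intermediate
18 | aryllithium from 17 (Li in place of Br) | CC(C)=CCc1cc(C(=C)Oc2c([Li])ccc(O[Si](C)(C)C(C)(C)C)c2CC=C(C)C)cc(CC=C(C)C)c1O[Si](C)(C)C(C)(C)C | intermediate
19 | lithium hemiaminolate from 18 and DMF (ArCH(OLi)NMe2) | CC(C)=CCc1cc(C(=C)Oc2c(C(O[Li])N(C)C)ccc(O[Si](C)(C)C(C)(C)C)c2CC=C(C)C)cc(CC=C(C)C)c1O[Si](C)(C)C(C)(C)C | intermediate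
20 | 4-(tert-butyldimethylsilyloxy)-2-{1-[4-(tert-butyldimethylsilyloxy)-3,5-bis(3-methylbut-2-enyl)phenyl]vinyloxy}-3-(3-methylbut-2-enyl)benzaldehyde | CC(C)=CCc1cc(C(=C)Oc2c(C=O)ccc(O[Si](C)(C)C(C)(C)C)c2CC=C(C)C)cc(CC=C(C)C)c1O[Si](C)(C)C(C)(C)C | intermediate
21 | (2S)-7-(tert-butyldimethylsilyloxy)-2-[4-(tert-butyldimethylsilyloxy)-3,5-bis(3-methylbut-2-enyl)phenyl]-8-(3-methylbut-2-enyl)chroman-4-one | CC(C)=CCc1cc([C@@H]2CC(=O)c3ccc(O[Si](C)(C)C(C)(C)C)c(CC=C(C)C)c3O2)cc(CC=C(C)C)c1O[Si](C)(C)C(C)(C)C | intermediate
22 | sophoranone, (2S)-7-hydroxy-2-[4-hydroxy-3,5-bis(3-methylbut-2-enyl)phenyl]-8-(3-methylbut-2-enyl)chroman-4-one | CC(C)=CCc1cc([C@@H]2CC(=O)c3ccc(O)c(CC=C(C)C)c3O2)cc(CC=C(C)C)c1O | target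

**Step count**
Total: 14 steps. Longest linear sequence: 10 steps (steps 1–5 and 10–14, from resorcinol).

**Steps most likely to fail**

Step 13. The acyl rhodium hydride may lose CO faster than it adds across the electron-rich 1,1-disubstituted enol ether. Hydride transfer may also show poor facial selectivity, and traces of acid from the cationic catalyst may hydrolyse the enol ether. The fallback uses known chemistry and forms the C2–aryl bond instead, by enantioselective conjugate addition of an arylboronic acid to a chromone. It sets out from 5 and 13 (through their lithio derivatives 6 and 14, made as in steps 3 and 9) and comes back at 21. Aryllithium 6 would be acylated with N-methoxy-N-methylacetamide to give 1-[2,4-bis(methoxymethoxy)-3-prenylphenyl]ethanone F1, and HCl in methanol would then give 1-(2,4-dihydroxy-3-prenylphenyl)ethanone F2. TBSCl and imidazole should silylate only the 4-hydroxyl, the 2-hydroxyl being hydrogen-bonded to the ketone, to give 1-[4-(tert-butyldimethylsilyloxy)-2-hydroxy-3-prenylphenyl]ethanone F3. DMF dimethyl acetal in warm toluene would give the enaminone (E)-1-[4-(tert-butyldimethylsilyloxy)-2-hydroxy-3-prenylphenyl]-3-(dimethylamino)prop-2-en-1-one F4, which should cyclise on silica gel or with a trace of acid, with loss of dimethylamine, to 7-(tert-butyldimethylsilyloxy)-8-prenylchromen-4-one F5. Aryllithium 14 would be quenched with B(Oi-Pr)3 and hydrolysed to [4-(tert-butyldimethylsilyloxy)-3,5-diprenylphenyl]boronic acid F6. F5 and F6 would be joined with Pd(OCOCF3)2, a chiral tert-butyl pyridine-oxazoline ligand (antipode chosen for 2S), NH4PF6 and water in 1,2-dichloroethane at 60 °C; this addition of an aryl complex of divalent palladium to the chromone should give 21.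

Step 12. n-BuLi or the aryllithium may add to the neighbouring aryloxystyrene, attack silicon of the aryl silyl ethers, or be protonated to the debrominated arene. The fallback avoids organolithiums: palladium-catalysed reductive carbonylation of the aryl bromide with Pd(OAc)2, di(1-adamantyl)-n-butylphosphine, CO/H2 (1:1, 5 bar) and TMEDA in toluene at 100 °C. It sets out from 17 and comes back at 20 in one operation, with no new compound (F0).

Step 5. Silylation may discriminate poorly between the two hydroxyls and give the wrong mono-silyl ether and the bis-silyl ether. The fallback differentiates the hydroxyls through the hydrogen bond to a formyl group and joins the fragments by C–O coupling. It sets out from 5 and 13 (again through 6 and 14) and comes back at 20. Aryllithium 6 would be quenched with DMF to give 2,4-bis(methoxymethoxy)-3-prenylbenzaldehyde F7, and HCl in methanol would give 2,4-dihydroxy-3-prenylbenzaldehyde F8. TBSCl and imidazole should silylate only the non-chelated 4-hydroxyl to give 4-(tert-butyldimethylsilyloxy)-2-hydroxy-3-prenylbenzaldehyde F9. Aryllithium 14 would be acylated with N-methoxy-N-methylacetamide to give 1-[4-(tert-butyldimethylsilyloxy)-3,5-diprenylphenyl]ethanone F10, which KN(SiMe3)2 and PhNTf2 at −78 °C would convert into 1-[4-(tert-butyldimethylsilyloxy)-3,5-diprenylphenyl]vinyl trifluoromethanesulfonate F11. F9 and F11 would be coupled with Pd2(dba)3, 2-(di-tert-butylphosphino)biphenyl and K3PO4 in toluene at 80 °C (enol triflate–phenol coupling at zerovalent palladium) to give 20. This coupling is demanding for a hindered, chelating phenol, which is why it is held in reserve.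

**Further compounds**
F1 | step 13 | 1-[2,4-bis(methoxymethoxy)-3-(3-methylbut-2-enyl)phenyl]ethanone | CC(=O)c1ccc(OCOC)c(CC=C(C)C)c1OCOC
F2 | step 13 | 1-[2,4-dihydroxy-3-(3-methylbut-2-enyl)phenyl]ethanone | CC(=O)c1ccc(O)c(CC=C(C)C)c1O
F3 | step 13 | 1-[4-(tert-butyldimethylsilyloxy)-2-hydroxy-3-(3-methylbut-2-enyl)phenyl]ethanone | CC(=O)c1ccc(O[Si](C)(C)C(C)(C)C)c(CC=C(C)C)c1O
F4 | step 13 | (E)-1-[4-(tert-butyldimethylsilyloxy)-2-hydroxy-3-(3-methylbut-2-enyl)phenyl]-3-(dimethylamino)prop-2-en-1-one | CN(C)/C=C/C(=O)c1ccc(O[Si](C)(C)C(C)(C)C)c(CC=C(C)C)c1O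
F5 | step 13 | 7-(tert-butyldimethylsilyloxy)-8-(3-methylbut-2-enyl)-4H-chromen-4-one | O=c1ccoc2c(CC=C(C)C)c(O[Si](C)(C)C(C)(C)C)ccc12
F6 | step 13 | [4-(tert-butyldimethylsilyloxy)-3,5-bis(3-methylbut-2-enyl)phenyl]boronic acid | CC(C)=CCc1cc(B(O)O)cc(CC=C(C)C)c1O[Si](C)(C)C(C)(C)C
F0 | step 12 | none | none
F7 | step 5 | 2,4-bis(methoxymethoxy)-3-(3-methylbut-2-enyl)benzaldehyde | O=Cc1ccc(OCOC)c(CC=C(C)C)c1OCOC
F8 | step 5 | 2,4-dihydroxy-3-(3-methylbut-2-enyl)benzaldehyde | O=Cc1ccc(O)c(CC=C(C)C)c1O
F9 | step 5 | 4-(tert-butyldimethylsilyloxy)-2-hydroxy-3-(3-methylbut-2-enyl)benzaldehyde | O=Cc1ccc(O[Si](C)(C)C(C)(C)C)c(CC=C(C)C)c1O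
F10 | step 5 | 1-[4-(tert-butyldimethylsilyloxy)-3,5-bis(3-methylbut-2-enyl)phenyl]ethanone | CC(=O)c1cc(CC=C(C)C)c(O[Si](C)(C)C(C)(C)C)c(CC=C(C)C)c1
F11 | step 5 | 1-[4-(tert-butyldimethylsilyloxy)-3,5-bis(3-methylbut-2-enyl)phenyl]vinyl trifluoromethanesulfonate | C=C(OS(=O)(=O)C(F)(F)F)c1cc(CC=C(C)C)c(O[Si](C)(C)C(C)(C)C)c(CC=C(C)C)c1
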